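**Retrosynthetic overview**

1. Atom labels follow germacrane numbering (ring C1–C10, lactone C11–C13, ester carbon C14). The strategy rests on the γ-lactone ring (O6–C12–C11–C7–C6) sharing only the C6–C7 edge with the ten-membered carbocycle: C7 lies 1,5 to a carbene carbon C11 carried on an O6 ester, so the lactone can be closed last, by C7–H insertion, onto a ring that still has CH2 at C7.
2. Target ⇒ O9 desilylation and Horner–Wadsworth–Emmons methylenation (C13) ⇒ phosphonolactone 29 ⇒ C7–C11 disconnection (carbenoid C–H insertion) ⇒ ring diazophosphonoacetate 28.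
3. 28 ⇒ C1=C10 by ring-closing metathesis of the open-chain acrylate/terminal alkene 26, in which C4, C5, C6, C8 and C9 are already set.
4. 26 ⇒ C5–C6 (Nozaki–Hiyama–Kishi coupling of iodide 20 with aldehyde 17, then CBS reduction and hydroxyl-directed epoxidation); O8 ester (acid 13 from tiglic acid); C7–C8 (Brown allylation of aldehyde 7); C9–C10 (Baylis–Hillman adduct 3, kinetically resolved).
5. Ring order: oxirane of acid 13 (step 7), C4–C5 oxirane (step 15), ten-membered carbocycle (step 17), γ-lactone (step 19).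

Key step: step 19

Assumption: in the kinetic resolution of 3 the acrylate double bond is taken to be inert to the titanium–tartrate catalyst, so the usual rule for secondary allylic alcohols applies to the propenyl group and the L-(+) ligand consumes (R)-3.

**Route**

Step 1
Reactants: 1 (E)-but-2-enal (crotonaldehyde); 2 methyl acrylate
Product: 3 rac-methyl (4E)-3-hydroxy-2-methylidenehex-4-enoate
Conditions: DABCO (0.3 equiv), neat (2 in excess), rt, several days
Reagents that add atoms: none
Why: The Morita–Baylis–Hillman reaction joins the acrylate α-carbon (C10) to the aldehyde carbon (C9) by 1,2-addition under amine catalysis; the carbinol forms as a racemate that is resolved in step 2.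

Step 2
Reactants: 3 rac-methyl (4E)-3-hydroxy-2-methylidenehex-4-enoate
Product: 4 methyl (3S,4E)-3-hydroxy-2-methylidenehex-4-enoate
Conditions: Ti(OiPr)4, L-(+)-diisopropyl tartrate, tBuOOH (0.6 equiv), 4 Å MS, CH2Cl2, −20 °C
Reagents that add atoms: none
Why: In this Sharpless kinetic resolution the titanium–tartrate catalyst should epoxidise the propenyl group of (R)-3 much faster than that of (S)-3 and leave the electron-poor acrylate alone, so the unreacted (S)-alcohol, which has the C9 configuration of the target, is recovered.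

Step 3
Reactants: 4 methyl (3S,4E)-3-hydroxy-2-methylidenehex-4-enoate
Product: 5 methyl (3S,4E)-3-[(tert-butyldimethylsilyl)oxy]-2-methylidenehex-4-enoate
Conditions: TBSCl, imidazole, DMF, rt
Reagents that add atoms: tert-butyldimethylsilyl chloride, CC(C)(C)[Si](C)(C)Cl
Why: Standard silylation of a secondary allylic alcohol under neutral conditions installs the O9 protecting group that stays until the last step; no stereocentre is touched.

Step 4
Reactants: 5 methyl (3S,4E)-3-[(tert-butyldimethylsilyl)oxy]-2-methylidenehex-4-enoate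
Product: 7 methyl (3R)-3-[(tert-butyldimethylsilyl)oxy]-2-methylidene-4-oxobutanoate, via secondary ozonide 6 (not isolated)
Conditions: O3, CH2Cl2, −78 °C (Sudan Red 7B end point); then Me2S, −78 °C → rt
Reagents that add atoms: ozone, [O-][O+]=O
Why: Ozonolysis should cleave the electron-rich 1,2-disubstituted propenyl alkene far faster than the acrylate, and neutral cold reduction of the ozonide unmasks C8 as the aldehyde without epimerising the α-silyloxy centre C9 (the descriptor changes to R only through priorities).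

Step 5
Reactants: 7 methyl (3R)-3-[(tert-butyldimethylsilyl)oxy]-2-methylidene-4-oxobutanoate
Product: 9 methyl (3R,4S)-3-[(tert-butyldimethylsilyl)oxy]-4-hydroxy-2-methylidenehept-6-enoate, via borinate ester 8 (not isolated)
Conditions: (−)-Ipc2B(allyl) [from (+)-α-pinene], Et2O, −78 °C; then pH 7 buffer, 30% H2O2, MeOH, 0 °C → rt
Reagents that add atoms: (−)-B-allyldiisopinocampheylborane, C=CCB([C@@H]1C[C@@H]2C[C@H]([C@H]1C)C2(C)C)[C@@H]1C[C@@H]2C[C@H]([C@H]1C)C2(C)C
Why: In this Brown allylation the borane delivers allyl to the Si face of the aldehyde through a chair transition state, which sets C8 as S and coincides with the Felkin–Anh preference of the α-silyloxy aldehyde (matched, O8/O9 anti); buffered peroxide then cleaves the borinate without attacking the acrylate.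

Step 6
Reactants: 10 tiglic acid
Product: 11 (E)-2-methylbut-2-en-1-ol
Conditions: LiAlH4, Et2O, 0 °C
Reagents that add atoms: none
Why: Hydride reduction of the carboxylic acid gives the primary allylic alcohol and should leave the trisubstituted E alkene intact at low temperature.

Step 7
Reactants: 11 (E)-2-methylbut-2-en-1-ol
Product: 12 [(2R,3R)-2,3-dimethyloxiran-2-yl]methanol
Conditions: Ti(OiPr)4 (10 mol%), D-(−)-diisopropyl tartrate (12 mol%), tBuOOH, 4 Å MS, CH2Cl2, −20 °C
Reagents that add atoms: tert-butyl hydroperoxide, CC(C)(C)OO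
Why: In this Sharpless asymmetric epoxidation of an E primary allylic alcohol the D-(−) ligand should direct oxygen to the face that gives the (2R,3R)-epoxy alcohol, the mirror image of the (2S,3S) outcome given by the L-(+) ligand with E allylic alcohols.

Step 8
Reactants: 12 [(2R,3R)-2,3-dimethyloxiran-2-yl]methanol
Product: 13 (2S,3R)-2,3-dimethyloxirane-2-carboxylic acid
Conditions: TEMPO (cat.), PhI(OAc)2, MeCN/H2O (1:1), 0 °C → rt
Reagents that add atoms: water, O
Why: TEMPO-catalysed oxidation takes the primary alcohol through the aldehyde hydrate to the acid under near-neutral conditions that an oxirane tolerates; C2 becomes S only because the priorities change.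

Step 9
Reactants: 9 methyl (3R,4S)-3-[(tert-butyldimethylsilyl)oxy]-4-hydroxy-2-methylidenehept-6-enoate; 13 (2S,3R)-2,3-dimethyloxirane-2-carboxylic acid
Product: 15 methyl (3R,4S)-3-[(tert-butyldimethylsilyl)oxy]-4-{[(2S,3R)-2,3-dimethyloxirane-2-carbonyl]oxy}-2-methylidenehept-6-enoate, via mixed anhydride 14 (not isolated)
Conditions: 13, 2,4,6-Cl3C6H2COCl, Et3N, toluene, rt; then 9, DMAP, rt
Reagents that add atoms: 2,4,6-trichlorobenzoyl chloride, O=C(Cl)c1c(Cl)cc(Cl)cc1Cl (its atoms appear in 14 only)
Why: In this Yamaguchi esterification DMAP attacks the unshielded glycidic carbonyl of the mixed anhydride and the acylpyridinium acylates the hindered O8–H; the quaternary α-carbon of the acid cannot enolise, so its configuration is safe.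

Step 10
Reactants: 15 methyl (3R,4S)-3-[(tert-butyldimethylsilyl)oxy]-4-{[(2S,3R)-2,3-dimethyloxirane-2-carbonyl]oxy}-2-methylidenehept-6-enoate
Product: 17 methyl (3R,4S)-3-[(tert-butyldimethylsilyl)oxy]-4-{[(2S,3R)-2,3-dimethyloxirane-2-carbonyl]oxy}-2-methylidene-6-oxohexanoate, via secondary ozonide 16 (not isolated)
Conditions: O3, CH2Cl2, −78 °C (Sudan Red 7B end point); then Me2S, −78 °C → rt
Reagents that add atoms: ozone, [O-][O+]=O
Why: Ozonolysis of the terminal alkene in the presence of the less reactive acrylate, stopped at the indicator end point, gives the C6 aldehyde, which is used at once because β-acyloxy aldehydes eliminate easily.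

Step 11
Reactants: 18 hex-1-en-5-yne
Product: 20 (1E)-1-iodo-2-methylhexa-1,5-diene, via alkenylalane 19 (not isolated)
Conditions: Me3Al, Cp2ZrCl2 (0.25 equiv), CH2Cl2, 0 °C → rt; then I2, THF, −30 → 0 °C
Reagents that add atoms: trimethylaluminium, C[Al](C)C; iodine, II
Why: Zirconium-catalysed Negishi carboalumination adds methyl and aluminium syn across the alkyne with the metal at the terminus, and iodinolysis with retention gives the E iodide (the later trans C3/C6 pair on the oxirane); the isolated terminal alkene should not be carbometallated.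

Step 12
Reactants: 17 methyl (3R,4S)-3-[(tert-butyldimethylsilyl)oxy]-4-{[(2S,3R)-2,3-dimethyloxirane-2-carbonyl]oxy}-2-methylidene-6-oxohexanoate; 20 (1E)-1-iodo-2-methylhexa-1,5-diene
Product: 21 methyl (3R,4S,6RS,7E)-3-[(tert-butyldimethylsilyl)oxy]-4-{[(2S,3R)-2,3-dimethyloxirane-2-carbonyl]oxy}-6-hydroxy-8-methyl-2-methylidenedodeca-7,11-dienoate
Conditions: CrCl2 (excess), NiCl2 (1 mol%), DMSO, rt
Reagents that add atoms: none
Why: In this Nozaki–Hiyama–Kishi coupling the nickel-generated alkenylchromium species adds only to the aldehyde, with retention of the E alkene and tolerance of acrylate, esters, oxirane and silyl ether; the C6 epimer mixture is harmless because C6 is oxidised next.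

Step 13
Reactants: 21 methyl (3R,4S,6RS,7E)-3-[(tert-butyldimethylsilyl)oxy]-4-{[(2S,3R)-2,3-dimethyloxirane-2-carbonyl]oxy}-6-hydroxy-8-methyl-2-methylidenedodeca-7,11-dienoate
Product: 22 methyl (3R,4S,7E)-3-[(tert-butyldimethylsilyl)oxy]-4-{[(2S,3R)-2,3-dimethyloxirane-2-carbonyl]oxy}-8-methyl-2-methylidene-6-oxododeca-7,11-dienoate
Conditions: Dess–Martin periodinane, CH2Cl2, 0 °C → rt
Reagents that add atoms: none
Why: Dess–Martin oxidation of the allylic alcohol gives the enone without any base strong enough to eliminate the β-acyloxy group.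

Step 14
Reactants: 22 methyl (3R,4S,7E)-3-[(tert-butyldimethylsilyl)oxy]-4-{[(2S,3R)-2,3-dimethyloxirane-2-carbonyl]oxy}-8-methyl-2-methylidene-6-oxododeca-7,11-dienoate
Product: 23 methyl (3R,4S,6S,7E)-3-[(tert-butyldimethylsilyl)oxy]-4-{[(2S,3R)-2,3-dimethyloxirane-2-carbonyl]oxy}-6-hydroxy-8-methyl-2-methylidenedodeca-7,11-dienoate
Conditions: (R)-2-methyl-CBS-oxazaborolidine, catecholborane, toluene, −78 °C
Reagents that add atoms: none
Why: In this Corey–Bakshi–Shibata reduction the (R)-oxazaborolidine binds the enone with the alkenyl group as the large substituent and should deliver hydride to give the 6S alcohol by reagent control; catecholborane at −78 °C should not hydroborate the terminal alkene or reduce the acrylate.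

Step 15
Reactants: 23 methyl (3R,4S,6S,7E)-3-[(tert-butyldimethylsilyl)oxy]-4-{[(2S,3R)-2,3-dimethyloxirane-2-carbonyl]oxy}-6-hydroxy-8-methyl-2-methylidenedodeca-7,11-dienoate
Product: 24 methyl (3R,4S,6S)-6-[(2R,3R)-3-(but-3-en-1-yl)-3-methyloxiran-2-yl]-3-[(tert-butyldimethylsilyl)oxy]-4-{[(2S,3R)-2,3-dimethyloxirane-2-carbonyl]oxy}-6-hydroxy-2-methylidenehexanoate
Conditions: mCPBA, CH2Cl2/aq. phosphate buffer (pH 7), 0 °C
Reagents that add atoms: 3-chloroperbenzoic acid, OOC(=O)c1cccc(Cl)c1
Why: In this hydroxyl-directed peracid epoxidation, allylic 1,3-strain with the C4 methyl (cis to C6) holds H6 in the alkene plane, so the hydrogen-bonded peracid should attack syn to the hydroxyl and give the threo (4R,5R) oxirane; the trisubstituted allylic alkene is far more reactive than the terminal alkene or the acrylate.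

Step 16
Reactants: 24 methyl (3R,4S,6S)-6-[(2R,3R)-3-(but-3-en-1-yl)-3-methyloxiran-2-yl]-3-[(tert-butyldimethylsilyl)oxy]-4-{[(2S,3R)-2,3-dimethyloxirane-2-carbonyl]oxy}-6-hydroxy-2-methylidenehexanoate; 25 (diethoxyphosphoryl)acetic acid
Product: 26 open-chain O6 (diethoxyphosphoryl)acetate of 24
Conditions: DCC, DMAP (cat.), CH2Cl2, 0 °C → rt
Reagents that add atoms: none
Why: Steglich esterification of the secondary O6–H with the phosphonoacetic acid under carbodiimide/DMAP activation; no stereocentre is affected.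

Step 17
Reactants: 26 open-chain O6 (diethoxyphosphoryl)acetate of 24
Product: 27 ten-membered (1(10)E,4R,5R,6S,8S,9R)-4,5-epoxy enoate with C7 methylene; O6 (diethoxyphosphoryl)acetate; O8 epoxy ester; O9 TBS ether; C14 methyl ester
Conditions: second-generation Hoveyda–Grubbs catalyst RuCl2(H2IMes)(=CH-C6H4-2-OiPr) (10 mol%), toluene (1 mM), 80 °C
Reagents that add atoms: none
Why: In this ring-closing metathesis the catalyst loads on the unhindered terminal alkene and closes onto the 1,1-disubstituted acrylate with loss of ethene; the ten-membered ring should favour C1=C10 with C9 and C2 cis, which is the E enoate of the target, and the C4=C5 alkene that could have closed a six-membered ring is already an oxirane.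

Step 18
Reactants: 27 ten-membered O6 (diethoxyphosphoryl)acetate
Product: 28 ten-membered O6 diazo(diethoxyphosphoryl)acetate (4R,5R,6S,8S,9R)
Conditions: 4-AcNH-C6H4SO2N3, DBU, MeCN, 0 °C → rt
Reagents that add atoms: 4-acetamidobenzenesulfonyl azide, CC(=O)Nc1ccc(cc1)S(=O)(=O)N=[N+]=[N-]
Why: In this Regitz diazo transfer DBU deprotonates the carbon between P=O and C=O and the carbanion takes N2 from the sulfonyl azide; the step follows metathesis because a diazo group would destroy the ruthenium carbene.

Step 19
Reactants: 28 ten-membered O6 diazo(diethoxyphosphoryl)acetate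
Product: 29 trans-fused α-(diethoxyphosphoryl)-γ-lactone (4R,5R,6S,7S,8S,9R,11S; 7S here is the same geometry as 7R in the target)
Conditions: Rh2(OAc)4 (2 mol%), ClCH2CH2Cl (5 mM, slow addition of 28), 80 °C
Reagents that add atoms: none
Why: Rh2(OAc)4 should release N2 from 28 to give an electrophilic dirhodium carbenoid at C11 that inserts into a C7–H bond through a concerted three-centre transition state with retention at C7; the closest known reaction type is the rhodium-catalysed intramolecular C–H insertion of α-diazo-α-phosphonoacetates of secondary alcohols to α-phosphono-γ-butyrolactones. The γ-lactone (O6–C12–C11–C7–C6) closes in the 1,5-insertion mode, which is preferred over the 1,6 mode at C8–H (also deactivated by its acyloxy group) and over the 1,4 mode at C6–H. C7 is set by which of its two hydrogens lies gauche to the C6–O6 bond: the anti-1,3 pair of acyloxy groups at C6 and C8 should favour an extended C5–C6–C7–C8 segment in which only the hydrogen leading to the trans ring fusion is within reach, while C11 forms with phosphorus anti to C8 and is erased in step 20. The step also needs chemoselectivity: the other 1,5 C–H bond, on oxirane carbon C5, has high s-character and should be inert, the oxirane oxygen is a weak donor whose ylide would be strained and reversible, and the only alkene, C1=C10, is electron-poor and trisubstituted, so cyclopropanation is not expected. Slow addition at high dilution should suppress carbene dimerisation. The trans outcome on a ten-membered ring rests on this conformational argument and not on precedent, and the C7–H bonds are inductively deactivated by two β-acyloxy groups, so this is the step on which the route stands or falls.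

Step 20
Reactants: 29 trans-fused α-(diethoxyphosphoryl)-γ-lactone
Product: 30 O9 tert-butyldimethylsilyl ether of the target (α-methylene lactone)
Conditions: 37% aq. HCHO, K2CO3, THF, 0 °C
Reagents that add atoms: formaldehyde, C=O
Why: In this Horner–Wadsworth–Emmons olefination carbonate deprotonates C11 between phosphonate and lactone carbonyl and the anion condenses with formaldehyde to the exocyclic C11=C13 alkene, which also removes the C11 stereocentre; mild base and short contact at 0 °C should spare the esters.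

Step 21
Reactants: 30 O9 tert-butyldimethylsilyl ether of the target
Product: 31 target CNP0262846.1
Conditions: Bu4NF, AcOH (1:1), THF, 0 °C → rt
Reagents that add atoms: none
Why: Fluoride-induced silyl ether cleavage buffered with acetic acid keeps the medium non-basic, so the O8 ester should not migrate to O9 and the α-methylene lactone should not take up nucleophiles; no stereocentre is touched.

**Compound list**

1 | (E)-but-2-enal (crotonaldehyde) | C/C=C/C=O | starting material
2 | methyl acrylate | C=CC(=O)OC | starting material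
3 | rac-methyl (4E)-3-hydroxy-2-methylidenehex-4-enoate | C/C=C/C(O)C(=C)C(=O)OC | intermediate
4 | methyl (3S,4E)-3-hydroxy-2-methylidenehex-4-enoate | C/C=C/[C@H](O)C(=C)C(=O)OC | intermediate
5 | methyl (3S,4E)-3-[(tert-butyldimethylsilyl)oxy]-2-methylidenehex-4-enoate | C/C=C/[C@H](O[Si](C)(C)C(C)(C)C)C(=C)C(=O)OC | intermediate
6 | secondary ozonide of 5: methyl (3R)-3-[(tert-butyldimethylsilyl)oxy]-2-methylidene-3-(5-methyl-1,2,4-trioxolan-3-yl)propanoate | CC1OOC(O1)[C@H](O[Si](C)(C)C(C)(C)C)C(=C)C(=O)OC | intermediate (not isolated)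
7 | methyl (3R)-3-[(tert-butyldimethylsilyl)oxy]-2-methylidene-4-oxobutanoate | O=C[C@H](O[Si](C)(C)C(C)(C)C)C(=C)C(=O)OC | intermediate
8 | borinate ester: methyl (3R,4S)-3-[(tert-butyldimethylsilyl)oxy]-4-[(diisopinocampheylboranyl)oxy]-2-methylidenehept-6-enoate | C=CC[C@H](OB([C@@H]1C[C@@H]2C[C@H]([C@H]1C)C2(C)C)[C@@H]1C[C@@H]2C[C@H]([C@H]1C)C2(C)C)[C@H](O[Si](C)(C)C(C)(C)C)C(=C)C(=O)OC | intermediate (not isolated)
9 | methyl (3R,4S)-3-[(tert-butyldimethylsilyl)oxy]-4-hydroxy-2-methylidenehept-6-enoate | C=CC[C@H](O)[C@H](O[Si](C)(C)C(C)(C)C)C(=C)C(=O)OC | intermediate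
10 | tiglic acid, (E)-2-methylbut-2-enoic acid | C/C=C(\C)C(=O)O | starting material
11 | (E)-2-methylbut-2-en-1-ol | C/C=C(\C)CO | intermediate
12 | [(2R,3R)-2,3-dimethyloxiran-2-yl]methanol | OC[C@@]1(C)O[C@@H]1C | intermediate
13 | (2S,3R)-2,3-dimethyloxirane-2-carboxylic acid | OC(=O)[C@@]1(C)O[C@@H]1C | intermediate
14 | mixed anhydride of 13 with 2,4,6-trichlorobenzoic acid | O=C(OC(=O)[C@@]1(C)O[C@@H]1C)c1c(Cl)cc(Cl)cc1Cl | intermediate (not isolated)
15 | methyl (3R,4S)-3-[(tert-butyldimethylsilyl)oxy]-4-{[(2S,3R)-2,3-dimethyloxirane-2-carbonyl]oxy}-2-methylidenehept-6-enoate | C=CC[C@H](OC(=O)[C@@]1(C)O[C@@H]1C)[C@H](O[Si](C)(C)C(C)(C)C)C(=C)C(=O)OC | intermediate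
16 | secondary ozonide of 15: methyl (3R,4S)-3-[(tert-butyldimethylsilyl)oxy]-4-{[(2S,3R)-2,3-dimethyloxirane-2-carbonyl]oxy}-2-methylidene-5-(1,2,4-trioxolan-3-yl)pentanoate | C1OOC(O1)C[C@H](OC(=O)[C@@]1(C)O[C@@H]1C)[C@H](O[Si](C)(C)C(C)(C)C)C(=C)C(=O)OC | intermediate (not isolated)
17 | methyl (3R,4S)-3-[(tert-butyldimethylsilyl)oxy]-4-{[(2S,3R)-2,3-dimethyloxirane-2-carbonyl]oxy}-2-methylidene-6-oxohexanoate | O=CC[C@H](OC(=O)[C@@]1(C)O[C@@H]1C)[C@H](O[Si](C)(C)C(C)(C)C)C(=C)C(=O)OC | intermediate
18 | hex-1-en-5-yne | C=CCCC#C | starting material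
19 | dimethyl[(1E)-2-methylhexa-1,5-dien-1-yl]alumane | C=CCC/C(C)=C/[Al](C)C | intermediate (not isolated)
20 | (1E)-1-iodo-2-methylhexa-1,5-diene | C=CCC/C(C)=C/I | intermediate
21 | methyl (3R,4S,6RS,7E)-3-[(tert-butyldimethylsilyl)oxy]-4-{[(2S,3R)-2,3-dimethyloxirane-2-carbonyl]oxy}-6-hydroxy-8-methyl-2-methylidenedodeca-7,11-dienoate | C=CCC/C(C)=C/C(O)C[C@H](OC(=O)[C@@]1(C)O[C@@H]1C)[C@H](O[Si](C)(C)C(C)(C)C)C(=C)C(=O)OC | intermediate
22 | methyl (3R,4S,7E)-3-[(tert-butyldimethylsilyl)oxy]-4-{[(2S,3R)-2,3-dimethyloxirane-2-carbonyl]oxy}-8-methyl-2-methylidene-6-oxododeca-7,11-dienoate | C=CCC/C(C)=C/C(=O)C[C@H](OC(=O)[C@@]1(C)O[C@@H]1C)[C@H](O[Si](C)(C)C(C)(C)C)C(=C)C(=O)OC | intermediate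
23 | methyl (3R,4S,6S,7E)-3-[(tert-butyldimethylsilyl)oxy]-4-{[(2S,3R)-2,3-dimethyloxirane-2-carbonyl]oxy}-6-hydroxy-8-methyl-2-methylidenedodeca-7,11-dienoate | C=CCC/C(C)=C/[C@@H](O)C[C@H](OC(=O)[C@@]1(C)O[C@@H]1C)[C@H](O[Si](C)(C)C(C)(C)C)C(=C)C(=O)OC | intermediate
24 | methyl (3R,4S,6S)-6-[(2R,3R)-3-(but-3-en-1-yl)-3-methyloxiran-2-yl]-3-[(tert-butyldimethylsilyl)oxy]-4-{[(2S,3R)-2,3-dimethyloxirane-2-carbonyl]oxy}-6-hydroxy-2-methylidenehexanoate | C=CCC[C@@]1(C)O[C@@H]1[C@@H](O)C[C@H](OC(=O)[C@@]1(C)O[C@@H]1C)[C@H](O[Si](C)(C)C(C)(C)C)C(=C)C(=O)OC | intermediate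
25 | (diethoxyphosphoryl)acetic acid | CCOP(=O)(OCC)CC(=O)O | starting material
26 | open-chain O6 (diethoxyphosphoryl)acetate of 24: methyl (3R,4S,6S)-6-[(2R,3R)-3-(but-3-en-1-yl)-3-methyloxiran-2-yl]-3-[(tert-butyldimethylsilyl)oxy]-6-{[(diethoxyphosphoryl)acetyl]oxy}-4-{[(2S,3R)-2,3-dimethyloxirane-2-carbonyl]oxy}-2-methylidenehexanoate | C=CCC[C@@]1(C)O[C@@H]1[C@@H](OC(=O)CP(=O)(OCC)OCC)C[C@H](OC(=O)[C@@]1(C)O[C@@H]1C)[C@H](O[Si](C)(C)C(C)(C)C)C(=C)C(=O)OC | intermediate
27 | ten-membered (1(10)E,4R,5R,6S,8S,9R)-4,5-epoxy enoate with C7 methylene; O6 (diethoxyphosphoryl)acetate; O8 (2S,3R)-2,3-dimethyloxirane-2-carboxylate; O9 TBS ether; C14 methyl ester | CCOP(=O)(OCC)CC(=O)O[C@H]2C[C@H](OC(=O)[C@@]1(C)O[C@@H]1C)[C@H](O[Si](C)(C)C(C)(C)C)/C(C(=O)OC)=C\CC[C@@]3(C)O[C@H]23 | intermediate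
28 | as 27 but O6 diazo(diethoxyphosphoryl)acetate (key-step precursor) | CCOP(=O)(OCC)C(=[N+]=[N-])C(=O)O[C@H]2C[C@H](OC(=O)[C@@]1(C)O[C@@H]1C)[C@H](O[Si](C)(C)C(C)(C)C)/C(C(=O)OC)=C\CC[C@@]3(C)O[C@H]23 | intermediate
29 | trans-fused 11-(diethoxyphosphoryl)-12,6-lactone (4R,5R,6S,7S,8S,9R,11S); O8 epoxy ester; O9 TBS ether (key-step product) | CCOP(=O)(OCC)[C@@H]1C(=O)O[C@H]2[C@H]1[C@H](OC(=O)[C@@]4(C)O[C@@H]4C)[C@H](O[Si](C)(C)C(C)(C)C)/C(C(=O)OC)=C\CC[C@@]3(C)O[C@H]23 | intermediate
30 | O9 tert-butyldimethylsilyl ether of the target (4R,5R,6S,7S,8S,9R) | C=C1C(=O)O[C@H]2[C@H]1[C@H](OC(=O)[C@@]1(C)O[C@@H]1C)[C@H](O[Si](C)(C)C(C)(C)C)/C(C(=O)OC)=C\CC[C@@]1(C)O[C@H]21 | intermediate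
31 | CNP0262846.1: methyl (1(10)E,4R,5R,6S,7R,8S,9R)-8-{[(2S,3R)-2,3-dimethyloxirane-2-carbonyl]oxy}-4,5-epoxy-9-hydroxygermacra-1(10),11(13)-dien-12,6-olid-14-oate | C=C1C(=O)O[C@H]2[C@H]1[C@H](OC(=O)[C@@]1(C)O[C@@H]1C)[C@H](O)/C(C(=O)OC)=C\CC[C@@]1(C)O[C@H]21 | target

**Step count and risks**

Total steps: 21. Longest linear sequence: 17 steps (1–5, 9, 10, 12–21).

1. Step 19 (carbenoid C–H insertion). What may go wrong: capture of the carbenoid by the C4–C5 oxirane oxygen (ylide formation and loss of the epoxide), insertion into the C7 hydrogen that gives the cis-fused lactone because the ring adopts another conformer, or sluggish insertion into the deactivated C7–H bonds so that carbene dimerisation takes over. Fallback: make the same bond before ring closure, where trans selectivity of 1,5-insertion in open chains is established. It sets out from 26. Diazo transfer (4-acetamidobenzenesulfonyl azide, DBU) should give the open-chain diazophosphonoacetate F1. Rh2(OAc)4 in hot 1,2-dichloroethane should then close the lactone through a chair-like transition state with both substituents pseudo-equatorial, giving the open-chain trans α-phosphono-γ-butyrolactone F2. Ring-closing metathesis of F2 (second-generation Hoveyda–Grubbs catalyst, dilute toluene, 80 °C) closes C1=C10 and comes back to the route at 29.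

2. Step 17 (ring-closing metathesis). What may go wrong: slow engagement of the hindered, electron-poor acrylate together with the strain of the ten-membered ring lets intermolecular metathesis of the terminal alkene (dimers, oligomers) or catalyst decay win. Fallback: form C1=C10 between two molecules and close the ring at C5–C6 by a Nozaki–Hiyama–Kishi reaction, a known way to ten-membered carbocycles. It sets out from aldehyde 17 and iodide 20. Cross-metathesis (same catalyst, excess 20) should give the E enoate seco-aldehyde F3. CrCl2/NiCl2 in DMSO at high dilution should close the ring to the ten-membered allylic alcohol F4 (C6 epimers). Dess–Martin oxidation gives the ring enone F5, CBS reduction with the (R)-oxazaborolidine the 6S ring alcohol F6, and hydroxyl-directed epoxidation with mCPBA the ring epoxy alcohol F7. Esterification of F7 with 25 (DCC, DMAP) comes back to the route at 27. In this variant the reduction and the epoxidation take place on the ring, so their facial selectivity depends on the ring conformation and would have to be checked.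

3. Step 21 (final desilylation). What may go wrong: fluoride, or the alkoxide it liberates, triggers migration of the O8 acyl group to O9 or conjugate addition to the α-methylene lactone, or the hindered silyl ether is cleaved too slowly for the sensitive product to survive. Fallback: remove the silyl group before the methylene lactone exists. It sets out from 29. Et3N·3HF in MeCN should give the 9-hydroxy phosphonolactone F8, and the Horner–Wadsworth–Emmons reaction of F8 with aqueous formaldehyde and K2CO3 at 0 °C comes back to the route at 31.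

**Further compounds**

F1 | step 19 | open-chain diazophosphonoacetate (26 with N2 on the phosphonoacetate carbon) | C=CCC[C@@]1(C)O[C@@H]1[C@@H](OC(=O)C(=[N+]=[N-])P(=O)(OCC)OCC)C[C@H](OC(=O)[C@@]1(C)O[C@@H]1C)[C@H](O[Si](C)(C)C(C)(C)C)C(=C)C(=O)OC
F2 | step 19 | open-chain trans α-phosphono-γ-butyrolactone (29 with C1=C10 not yet closed: acrylate and but-3-enyl ends) | CCOP(=O)(OCC)[C@@H]1C(=O)O[C@H]([C@H]2O[C@]2(C)CCC=C)[C@H]1[C@H](OC(=O)[C@@]3(C)O[C@@H]3C)[C@H](O[Si](C)(C)C(C)(C)C)C(=C)C(=O)OC
F3 | step 17 | E enoate seco-aldehyde with terminal E vinyl iodide | O=CC[C@H](OC(=O)[C@@]1(C)O[C@@H]1C)[C@H](O[Si](C)(C)C(C)(C)C)/C(C(=O)OC)=C\CC/C(C)=C/I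
F4 | step 17 | ten-membered allylic alcohol (C6 epimers; C4=C5 E; C1=C10 enoate) | C1[C@H](OC(=O)[C@@]2(C)O[C@@H]2C)[C@H](O[Si](C)(C)C(C)(C)C)/C(C(=O)OC)=C\CC/C(C)=C/C1O
F5 | step 17 | ten-membered ring enone (C6 ketone) | C1[C@H](OC(=O)[C@@]2(C)O[C@@H]2C)[C@H](O[Si](C)(C)C(C)(C)C)/C(C(=O)OC)=C\CC/C(C)=C/C1=O
F6 | step 17 | ten-membered 6S allylic alcohol | C1[C@H](OC(=O)[C@@]2(C)O[C@@H]2C)[C@H](O[Si](C)(C)C(C)(C)C)/C(C(=O)OC)=C\CC/C(C)=C/[C@H]1O
F7 | step 17 | ten-membered (4R,5R,6S) epoxy alcohol (27 without the O6 acyl group) | O[C@H]2C[C@H](OC(=O)[C@@]1(C)O[C@@H]1C)[C@H](O[Si](C)(C)C(C)(C)C)/C(C(=O)OC)=C\CC[C@@]3(C)O[C@H]23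
F8 | step 21 | 9-hydroxy phosphonolactone (29 without the silyl group) | CCOP(=O)(OCC)[C@@H]1C(=O)O[C@H]2[C@H]1[C@H](OC(=O)[C@@]4(C)O[C@@H]4C)[C@H](O)/C(C(=O)OC)=C\CC[C@@]3(C)O[C@H]23
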